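**Retrosynthetic overview**

- Ciwujiatone ⇐ its bis(benzyl ether) ⇐ a cis-fused 6-aryl-3,7-dioxabicyclo[3.3.0]octan-2-one plus an aryllithium. The aroyl group and the CH2OH group are the two ends of a γ-lactone that holds C3 and C4 cis.
- Bicyclic lactone ⇐ benzyl-protected syringaldehyde plus 3-(bromomethyl)furan-2(5H)-one, cut at C2–C3 (chromium-catalysed asymmetric allylation) and at O1–C5 (5-endo oxa-Michael closure).
- Feature: in the oxolane (O1, C2 aryl, C3 CH2OH, C4 aroyl, C5), O1 and C2 are the C=O group of syringaldehyde; C3, C4 and C5 together with the CH2OH carbon and the ketone carbon are the five carbons of the bromomethylbutenolide.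
- Ring order: the butenolide first, by ring-closing metathesis of allyl 2-(bromomethyl)acrylate (radical bromination of 3-methylfuran-2(5H)-one is avoided because it attacks the ring C5–H, not the methyl group); then the oxolane in the key step. The lactone ring is opened afterwards and no further ring is made.

Key step: step 4

Assumption: the (S,S) enantiomer of ligand L, 1,8-bis[(4S)-4-isopropyl-4,5-dihydro-1,3-oxazol-2-yl]-3,6-diphenyl-9H-carbazole, is taken to deliver the allyl group to the Si face of the aldehyde (S carbinol); if the first run shows the opposite sense, the (R,R) ligand is used with no other change. The target is drawn as the open hydroxy ketone, although it may equilibrate with its bicyclic hemiketal.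

**Route**

Step 1
Reactants: 1 syringaldehyde
Product: 2 4-(benzyloxy)-3,5-dimethoxybenzaldehyde
Conditions: BnBr, K2CO3, DMF, rt
Reagents that add atoms: benzyl bromide BrCc1ccccc1
Why: Williamson etherification of the phenoxide with benzyl bromide; the aldehyde is inert, and the benzyl ether should withstand chromium, fluoride and aryllithium until hydrogenolysis at the end.

Step 2
Reactants: 3 2-(bromomethyl)acrylic acid; 4 allyl alcohol
Product: 5 allyl 2-(bromomethyl)acrylate (prop-2-en-1-yl 2-(bromomethyl)prop-2-enoate)
Conditions: TsOH·H2O (cat.), hydroquinone (trace), cyclohexane, reflux, Dean–Stark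
Reagents that add atoms: none
Why: Fischer esterification driven by azeotropic removal of water, as used for simple alkyl 2-(bromomethyl)acrylates; acid catalysis is chosen because amine bases and nucleophilic acylation catalysts attack the allylic bromide in an SN2′ sense.

Step 3
Reactants: 5 allyl 2-(bromomethyl)acrylate
Product: 6 3-(bromomethyl)furan-2(5H)-one
Conditions: second-generation Hoveyda–Grubbs catalyst [RuCl2(H2IMes)(=CH-C6H4-2-OiPr)] (5 mol %), CH2Cl2 (0.02 M), reflux
Reagents that add atoms: none
Why: Ring-closing metathesis of an allyl 2-substituted acrylate to a butenolide (a known route to 3-substituted furan-2(5H)-ones): the ruthenium alkylidene forms at the allyl group and closes onto the 1,1-disubstituted acrylate alkene with loss of ethene, which fixes the bromomethyl group on C3, and the phosphine-free catalyst leaves no phosphine to be alkylated by the allylic bromide.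

Step 4
Reactants: 2 4-(benzyloxy)-3,5-dimethoxybenzaldehyde; 6 3-(bromomethyl)furan-2(5H)-one
Product: 9 (1R,5R,6S)-6-[4-(benzyloxy)-3,5-dimethoxyphenyl]-3,7-dioxabicyclo[3.3.0]octan-2-one (cis-fused; aryl exo), via anti silyl ether 7 (not isolated), via anti hydroxy lactone 8 (not isolated)
Conditions: CrCl2 (10 mol %), ligand L (12 mol %), Mn powder (2 equiv), iPr2NEt (30 mol %), Me3SiCl (2 equiv), 6 (1.5 equiv), THF, rt; filter through silica (Et2O), concentrate; Bu4NF (1.1 equiv), THF, −78 to −30 °C; AcOH
Reagents that add atoms: none
Why: Proposed new method: bromide 6 is taken up by two equivalents of CrCl2 (divalent chromium, regenerated from trivalent chromium by Mn, while Me3SiCl frees the catalyst from the product alkoxide) to give a ligand-bound allylchromium that adds through its ring γ-carbon to aldehyde 2 in a closed chair transition state, and fluoride then frees the alkoxide of 7 (8 as its ammonium alkoxide), which adds to the exocyclic methylene carbon of the α-methylene lactone before the lactone enolate is protonated. The closest known reaction types are the catalytic asymmetric Nozaki–Hiyama–Kishi allylation of aldehydes with 2-(alkoxycarbonyl)allyl bromides and the base-promoted oxa-Michael cyclisation of γ-hydroxy α-methylene esters, which have not been joined on a bromomethylbutenolide to give a bicyclic ether lactone. The one ring closed is the oxolane, through O1–C5 bond formation by a 5-endo-trig oxa-Michael addition, formally disfavoured but assisted by the s-cis-locked, strongly electrophilic exo-methylene lactone and by the strain-free cis-bicyclo[3.3.0]octane that results. In oxolane numbering, C2 (S) is set by the chiral chromium complex, which leaves the Si face of the aldehyde open; C3 (R) by the chair, in which the aryl group and the ring CH2O arm of the E-configured allyl unit are both equatorial (anti adduct, hence trans C2/C3); C4 (R) by protonation of the enolate, which can give only the cis ring fusion. The step needs the oxa-Michael closure to outrun translactonisation and migration of the exocyclic alkene into the ring: attack of the alkoxide on the lactone carbonyl must pass a strained 2,6-dioxabicyclo[2.2.1]heptane adduct with an sp2 one-carbon bridge, the migration needs an allylic deprotonation at C3 that gains no enolate stabilisation, and the low temperature with an acetic acid quench before warming should keep alkoxide and enolate from equilibrating.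

Step 5
Reactants: 10 4-bromo-2,6-dimethoxyphenol
Product: 11 2-(benzyloxy)-5-bromo-1,3-dimethoxybenzene
Conditions: BnBr, K2CO3, DMF, rt
Reagents that add atoms: benzyl bromide BrCc1ccccc1
Why: Williamson etherification as in step 1; the aryl bromide is untouched.

Step 6
Reactants: 11 2-(benzyloxy)-5-bromo-1,3-dimethoxybenzene; 9 (1R,5R,6S)-6-[4-(benzyloxy)-3,5-dimethoxyphenyl]-3,7-dioxabicyclo[3.3.0]octan-2-one
Product: 14 {(3R,4R,5S)-5-[4-(benzyloxy)-3,5-dimethoxyphenyl]-4-(hydroxymethyl)oxolan-3-yl}[4-(benzyloxy)-3,5-dimethoxyphenyl]methanone, via aryllithium 12 (not isolated), via lithium hemiketal alkoxide 13 (not isolated)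
Conditions: 11 (1.2 equiv), n-BuLi (1.15 equiv), THF, −78 °C; cannulate onto 9 in THF, −78 °C; AcOH/THF at −78 °C, then aq. NH4Cl
Reagents that add atoms: none
Why: Bromine–lithium exchange gives aryllithium 12, and its addition to the γ-lactone at −78 °C (acyl substitution of a lactone by an organolithium, halted at the tetrahedral stage) should stop at alkoxide 13, so that the ketone is released only on the cold acidic quench, a second addition and enolisation at C4 are avoided, and the cis C3/C4 relationship of the lactone is carried unchanged into the hydroxy ketone.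

Step 7
Reactants: 14 the bis(benzyl ether) of step 6
Product: 15 ciwujiatone, (4-hydroxy-3,5-dimethoxyphenyl)[(3R,4R,5S)-5-(4-hydroxy-3,5-dimethoxyphenyl)-4-(hydroxymethyl)oxolan-3-yl]methanone
Conditions: H2 (1 atm), Pd/C (10 % Pd), EtOAc, rt; stop after 2 equiv H2
Reagents that add atoms: none
Why: Catalytic hydrogenolysis of the two aryl benzyl ethers, which should be cleaved much faster than the electron-rich aryl ketone is reduced or the cyclic benzylic C2–O1 bond is cut; the neutral conditions leave the epimerisable C4 untouched.

**Compound list**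

1 | syringaldehyde (4-hydroxy-3,5-dimethoxybenzaldehyde) | COc1cc(C=O)cc(OC)c1O | starting material
2 | 4-(benzyloxy)-3,5-dimethoxybenzaldehyde | COc1cc(C=O)cc(OC)c1OCc2ccccc2 | intermediate
3 | 2-(bromomethyl)acrylic acid | OC(=O)C(=C)CBr | starting material
4 | allyl alcohol (prop-2-en-1-ol) | OCC=C | starting material
5 | allyl 2-(bromomethyl)acrylate | C=CCOC(=O)C(=C)CBr | intermediate
6 | 3-(bromomethyl)furan-2(5H)-one | O=C1OCC=C1CBr | intermediate
7 | (4R)-4-[(S)-[4-(benzyloxy)-3,5-dimethoxyphenyl](trimethylsilyloxy)methyl]-3-methylideneoxolan-2-one, anti silyl ether (not isolated) | C[Si](C)(C)O[C@H](c1cc(OC)c(OCc2ccccc2)c(OC)c1)[C@H]3COC(=O)C3=C | intermediate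
8 | (4R)-4-[(S)-[4-(benzyloxy)-3,5-dimethoxyphenyl](hydroxy)methyl]-3-methylideneoxolan-2-one, anti hydroxy lactone, present as its tetrabutylammonium alkoxide (not isolated) | O[C@H](c1cc(OC)c(OCc2ccccc2)c(OC)c1)[C@H]3COC(=O)C3=C | intermediate
9 | (1R,5R,6S)-6-[4-(benzyloxy)-3,5-dimethoxyphenyl]-3,7-dioxabicyclo[3.3.0]octan-2-one, cis-fused, aryl exo | O=C1[C@H]2CO[C@H](c3cc(OC)c(OCc4ccccc4)c(OC)c3)[C@H]2CO1 | intermediate
10 | 4-bromo-2,6-dimethoxyphenol | COc1cc(Br)cc(OC)c1O | starting material
11 | 2-(benzyloxy)-5-bromo-1,3-dimethoxybenzene | COc1cc(Br)cc(OC)c1OCc2ccccc2 | intermediate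
12 | [4-(benzyloxy)-3,5-dimethoxyphenyl]lithium (not isolated) | [Li]c1cc(OC)c(OCc2ccccc2)c(OC)c1 | intermediate
13 | lithium alkoxide of the hemiketal from addition of 12 to the lactone carbonyl of 9; configuration at the new hemiketal carbon not defined (not isolated) | [Li]OC1(c2cc(OC)c(OCc3ccccc3)c(OC)c2)[C@H]4CO[C@H](c5cc(OC)c(OCc6ccccc6)c(OC)c5)[C@H]4CO1 | intermediate
14 | {(3R,4R,5S)-5-[4-(benzyloxy)-3,5-dimethoxyphenyl]-4-(hydroxymethyl)oxolan-3-yl}[4-(benzyloxy)-3,5-dimethoxyphenyl]methanone | COc1cc(C(=O)[C@H]2CO[C@H](c3cc(OC)c(OCc4ccccc4)c(OC)c3)[C@H]2CO)cc(OC)c1OCc5ccccc5 | intermediate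
15 | ciwujiatone | COc1cc(C(=O)[C@H]2CO[C@H](c3cc(OC)c(O)c(OC)c3)[C@H]2CO)cc(OC)c1O | target

**Step count**

Total: 7 steps. Longest linear sequence: 5 steps (steps 2, 3, 4, 6, 7).

**Steps most likely to fail**

1. Step 4 (proposed new method).
   - What may go wrong: after desilylation the alkoxide may add to the lactone carbonyl faster than to the methylene carbon (translactonisation, which moves the aryl carbinol into the lactone ring and opens a path to the isomeric 4-aryl bicycle). A racemic Mn-mediated background allylation may also erode the enantioselectivity.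

2. Step 6.
   - What may go wrong: collapse of the tetrahedral adduct before the quench, followed by a second addition of the aryllithium to the freed ketone; deprotonation of the lactone instead of addition; epimerisation at C4 of the ketone in the basic medium.
   - Fallback from 9 back to 14 through a Weinreb amide. Lactone 9 is opened with MeNH(OMe)·HCl and i-PrMgCl (THF, −20 °C) to (3R,4R,5S)-5-[4-(benzyloxy)-3,5-dimethoxyphenyl]-4-(hydroxymethyl)-N-methoxy-N-methyloxolane-3-carboxamide F1. The primary alcohol is silylated at once (t-BuMe2SiCl, imidazole, DMF) to the tert-butyldimethylsilyl ether F2, so that the lactone cannot re-form. Aryllithium 12 adds once, through the stable chelate, to give the silyl-protected ketone F3, and Bu4NF buffered with AcOH frees 14.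

3. Step 3.
   - What may go wrong: alkylation or decomposition of the ruthenium carbene by the reactive allylic bromide, and slow closure onto the electron-poor 1,1-disubstituted alkene, leading to oligomers.
   - Fallback from 4 back to 6, bringing the bromine in after the metathesis. Allyl alcohol 4 is acylated with acryloyl chloride (Et3N, CH2Cl2) to allyl acrylate F4 (also commercial). A Morita–Baylis–Hillman reaction with aqueous formaldehyde (DABCO, dioxane/H2O) gives allyl 2-(hydroxymethyl)acrylate F5. Ring-closing metathesis with the catalyst of step 3 gives 3-(hydroxymethyl)furan-2(5H)-one F6, and PBr3 in Et2O at 0 °C converts the allylic alcohol into 6.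

**Further compounds**

F1 | step 6 | (3R,4R,5S)-5-[4-(benzyloxy)-3,5-dimethoxyphenyl]-4-(hydroxymethyl)-N-methoxy-N-methyloxolane-3-carboxamide | CON(C)C(=O)[C@H]1CO[C@H](c2cc(OC)c(OCc3ccccc3)c(OC)c2)[C@H]1CO
F2 | step 6 | (3R,4R,5S)-5-[4-(benzyloxy)-3,5-dimethoxyphenyl]-4-[(tert-butyldimethylsilyloxy)methyl]-N-methoxy-N-methyloxolane-3-carboxamide | CON(C)C(=O)[C@H]1CO[C@H](c2cc(OC)c(OCc3ccccc3)c(OC)c2)[C@H]1CO[Si](C)(C)C(C)(C)C
F3 | step 6 | {(3R,4R,5S)-5-[4-(benzyloxy)-3,5-dimethoxyphenyl]-4-[(tert-butyldimethylsilyloxy)methyl]oxolan-3-yl}[4-(benzyloxy)-3,5-dimethoxyphenyl]methanone | COc1cc(C(=O)[C@H]2CO[C@H](c3cc(OC)c(OCc4ccccc4)c(OC)c3)[C@H]2CO[Si](C)(C)C(C)(C)C)cc(OC)c1OCc5ccccc5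
F4 | step 3 | allyl acrylate | C=CCOC(=O)C=C
F5 | step 3 | allyl 2-(hydroxymethyl)acrylate | C=CCOC(=O)C(=C)CO
F6 | step 3 | 3-(hydroxymethyl)furan-2(5H)-one | O=C1OCC=C1CO
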